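**Retrosynthetic overview**

- Hansfordiol C is traced back to its bis(methyl ether); the two phenols are unmasked last with BBr3. No ring is formed anywhere: the only ring, the benzene ring C1–C6, is bought as 3,5-dimethoxytoluene.
- Key disconnection C1'–C2' (benzylic CH2–CH2 of the side chain): the benzylic potassium compound of 3,5-dimethoxytoluene plus (S)-16-bromohexadecan-3-ol, the complete C16 chain with its hydroxyl left free. A C–H bond of a C9 commodity arene becomes the C–C bond, and the full C25 skeleton with all three oxygens and the stereocentre results in one operation.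
- Enabling feature: C1' is the methyl carbon on ring carbon C5, meta to the oxygens on C1 and C3. Its carbanion is delocalised into the ring (onto C2/C4/C6) but receives no lone-pair donation from either oxygen, so an amine-shuttled potassium metalation can be funnelled there and away from the ring C–H bonds flanked by OMe.
- Chain: C14'–C17' and the (S)-carbinol come from (S)-1,2-epoxybutane, C2'–C13' from dodec-11-enylmagnesium bromide (Cu-catalysed epoxide opening); radical anti-Markovnikov HBr addition then puts the leaving group on C2'.

Key step: step 3

Assumption: 12-bromododec-1-ene, (S)-1,2-epoxybutane and 3,5-dimethoxytoluene are taken as catalogue compounds; the side chain is numbered C1'–C17' from the benzylic carbon and the ring C1–C6 with oxygen on C1 and C3.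

Step 1
Reactants: 1 12-bromododec-1-ene; 2 (S)-1,2-epoxybutane [(S)-2-ethyloxirane]
Product: 4 (S)-hexadec-15-en-3-ol, via dodec-11-en-1-ylmagnesium bromide 3 (not isolated)
Conditions: Mg, THF, rt; then CuI (10 mol%), 2, −30 → 0 °C; aq. NH4Cl
Reagents that add atoms: none
Why: Copper-catalysed Grignard opening of a terminal epoxide (SN2 at the unsubstituted CH2 of 2): the C–O bond at the stereocentre is never broken, so the (S) configuration of 2 becomes C3 of 4 unchanged, the descriptor staying S because the priority order O > CH2 chain > ethyl is kept.

Step 2
Reactants: 4 (S)-hexadec-15-en-3-ol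
Product: 5 (S)-16-bromohexadecan-3-ol
Conditions: HBr (g), dibenzoyl peroxide (cat.), hexane, hν, 0 °C
Reagents that add atoms: hydrogen bromide, Br
Why: Kharasch anti-Markovnikov radical-chain hydrobromination: Br• adds to the terminal CH2 to give the secondary radical, which abstracts H from HBr, while the cold apolar medium disfavours ionic Markovnikov addition and substitution of the secondary alcohol; the remote stereocentre is not involved and no new one is formed.

Step 3
Reactants: 6 3,5-dimethoxytoluene (1,3-dimethoxy-5-methylbenzene); 5 (S)-16-bromohexadecan-3-ol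
Product: 8 (S)-17-(3,5-dimethoxyphenyl)heptadecan-3-ol, via (3,5-dimethoxybenzyl)potassium 7 (not isolated)
Conditions: 6 (2.4 equiv), n-BuLi, KOt-Bu, TMP(H) (2.4 equiv each), THF, −78 °C; then 5 (1.0 equiv), −78 → 0 °C; H2O
Reagents that add atoms: none
Why: Lateral (benzylic) C–H metalation followed by SN2 alkylation: n-BuLi/KOt-Bu deprotonates 6 kinetically at ring C–H bonds next to OMe, and TMP(H), through the mixed Li/K amide it forms, shuttles protons until the metal rests on the benzylic carbon as the ring-delocalised benzylpotassium 7, which then displaces bromide from the primary CH2Br of 5 and so forms the C1'–C2' bond. The closest known reaction type is the benzylic metalation of methoxy-substituted toluenes with BuLi/KOt-Bu/TMP(H) and trapping of the benzylpotassium with primary alkyl halides. No ring is closed and no stereocentre is formed; the carbinol centre of 5 is a spectator whose O–H is removed by the first equivalent of 7 (returning 6) and whose C–O and C–H bonds are not touched, so its (S) configuration is carried into 8. The step needs benzylic instead of ring metalation and substitution instead of elimination or O-alkylation: the first should be secured because the methyl carbon is meta to both oxygens, so its carbanion is stabilised by the ring and by two inductively withdrawing oxygens without receiving lone-pair donation, while the amine-mediated equilibration drains the ring-metalated species flanked by OMe; the second should be secured by the unhindered primary bromide, the soft delocalised carbanion and the low temperature, at which the alkoxide of 5 is a far poorer nucleophile than 7.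

Step 4
Reactants: 8 (S)-17-(3,5-dimethoxyphenyl)heptadecan-3-ol
Product: 9 Hansfordiol C, 5-[(S)-15-hydroxyheptadecyl]benzene-1,3-diol
Conditions: BBr3 (4 equiv), CH2Cl2, −78 → 0 °C; H2O
Reagents that add atoms: none
Why: Lewis-acid O-demethylation of aryl methyl ethers with BBr3 (ether–BBr3 adduct, loss of MeBr, hydrolysis of the aryl borates on work-up): the secondary alcohol is held as a dibromoborate whose B–O and not C–O bond is cleaved by water, so the (S) centre should be returned unchanged at or below 0 °C.

**Compound list**

1 | 12-bromododec-1-ene | C=CCCCCCCCCCCBr | starting material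
2 | (S)-1,2-epoxybutane [(S)-2-ethyloxirane] | CC[C@H]1CO1 | starting material
3 | dodec-11-en-1-ylmagnesium bromide | C=CCCCCCCCCCC[Mg]Br | intermediate (not isolated)
4 | (S)-hexadec-15-en-3-ol | CC[C@H](O)CCCCCCCCCCCC=C | intermediate
5 | (S)-16-bromohexadecan-3-ol | CC[C@H](O)CCCCCCCCCCCCCBr | intermediate
6 | 3,5-dimethoxytoluene (1,3-dimethoxy-5-methylbenzene) | COc1cc(C)cc(OC)c1 | starting material
7 | (3,5-dimethoxybenzyl)potassium | [K+].[CH2-]c1cc(OC)cc(OC)c1 | intermediate (not isolated)
8 | (S)-17-(3,5-dimethoxyphenyl)heptadecan-3-ol | CC[C@H](O)CCCCCCCCCCCCCCc1cc(OC)cc(OC)c1 | intermediate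
9 | Hansfordiol C, 5-[(S)-15-hydroxyheptadecyl]benzene-1,3-diol | CC[C@H](O)CCCCCCCCCCCCCCc1cc(O)cc(O)c1 | target

Total step count: 4. Longest linear sequence: 4 steps (1 → 4 → 5 → 8 → 9).

**Steps most likely to fail**

Step 3 (key step). The proton shuttle may not move the metal completely from the ring positions flanked by OMe to the benzylic carbon, which would lead to ring alkylation, and the strongly basic medium may eliminate HBr from 5. The fallback reverses the polarity of the same bond with a copper-catalysed Grignard coupling of the Kochi type. Setting out from 5, silylation (TBSCl, imidazole, DMF) would give (S)-[(16-bromohexadecan-3-yl)oxy](tert-butyl)dimethylsilane F1. Mg in THF would convert it into [(S)-14-(tert-butyldimethylsilyloxy)hexadecyl]magnesium bromide F2. With commercial 3,5-dimethoxybenzyl bromide (COc1cc(CBr)cc(OC)c1) and Li2CuCl4 (cat.) at −20 → 0 °C this should give (S)-tert-butyl{[17-(3,5-dimethoxyphenyl)heptadecan-3-yl]oxy}dimethylsilane F3. TBAF in THF would then bring the route back to 8.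

Step 4. Bromide may displace the dibromoborate at the carbinol carbon (loss or inversion of the C15' oxygen), or the second O-demethylation may stall unless the mixture is warmed, which raises the first risk. The fallback replaces methyl by benzyl ethers, removed by neutral hydrogenolysis; because benzylic ethers would not survive the base of step 3, the same C1'–C2' bond is made by a B-alkyl Suzuki–Miyaura coupling. Setting out from 4, 9-BBN (2.2 equiv, THF) would give (S)-9-[14-(9-borabicyclo[3.3.1]nonan-9-yloxy)hexadecyl]-9-borabicyclo[3.3.1]nonane F4. PdCl2(dppf) (cat.), aq. K3PO4 and commercial 3,5-bis(benzyloxy)benzyl bromide (BrCc1cc(OCc2ccccc2)cc(OCc2ccccc2)c1) in THF/DMF at 50 °C should give, after aqueous work-up, (S)-17-[3,5-bis(benzyloxy)phenyl]heptadecan-3-ol F5. H2, Pd/C in EtOAc/EtOH would then give 9 directly.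

Step 2. If the radical chain is poorly initiated, ionic Markovnikov addition and acid-promoted substitution at the carbinol compete. The fallback is a polar two-step anti-Markovnikov functionalisation. Setting out from 4, hydroboration with dicyclohexylborane (2.2 equiv, THF, 0 °C → rt) would give (S)-dicyclohexyl{14-[(dicyclohexylboranyl)oxy]hexadecyl}borane F6. Oxidation with NaOH/H2O2 would give (S)-hexadecane-1,14-diol F7. An Appel bromination with one equivalent of CBr4/PPh3 in CH2Cl2 at −20 °C, selective for the primary hydroxyl, would bring the route back to 5.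

**Further compounds**

F1 | step 3 | (S)-[(16-bromohexadecan-3-yl)oxy](tert-butyl)dimethylsilane | CC[C@H](O[Si](C)(C)C(C)(C)C)CCCCCCCCCCCCCBr
F2 | step 3 | [(S)-14-(tert-butyldimethylsilyloxy)hexadecyl]magnesium bromide | CC[C@H](O[Si](C)(C)C(C)(C)C)CCCCCCCCCCCCC[Mg]Br
F3 | step 3 | (S)-tert-butyl{[17-(3,5-dimethoxyphenyl)heptadecan-3-yl]oxy}dimethylsilane | CC[C@H](O[Si](C)(C)C(C)(C)C)CCCCCCCCCCCCCCc1cc(OC)cc(OC)c1
F4 | step 4 | (S)-9-[14-(9-borabicyclo[3.3.1]nonan-9-yloxy)hexadecyl]-9-borabicyclo[3.3.1]nonane | CC[C@H](OB1C2CCCC1CCC2)CCCCCCCCCCCCCB1C2CCCC1CCC2
F5 | step 4 | (S)-17-[3,5-bis(benzyloxy)phenyl]heptadecan-3-ol | CC[C@H](O)CCCCCCCCCCCCCCc1cc(OCc2ccccc2)cc(OCc2ccccc2)c1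
F6 | step 2 | (S)-dicyclohexyl{14-[(dicyclohexylboranyl)oxy]hexadecyl}borane | CC[C@H](OB(C1CCCCC1)C1CCCCC1)CCCCCCCCCCCCCB(C1CCCCC1)C1CCCCC1
F7 | step 2 | (S)-hexadecane-1,14-diol | CC[C@H](O)CCCCCCCCCCCCCO
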